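A small charge of initiator opened the meeting: the south-east run, at 7.4 mM, still held 21.1% of its starting material after 40.0 h. Four new flasks of the same recipe differ in c(initiator) and stop at 2.5 d.

in all of them: starting material 0.050 M

| flask | reagent | scavenger | initiator | remark | time |
|---|---|---|---|---|---|
| south-east | 0.075 M | 0.075 M | 7.4 mM | run made earlier |  |
| north-east | 0.075 M | 0.075 M | 24 mM | run made earlier |  |
| south-west | 0.075 M | 0.075 M | 51 mM | run made earlier |  |
| midnight | 0.0750 M | 0.0750 M | 8.0 mM |  | 2.5 d |
| spring | 0.0750 M | 0.0750 M | 15 mM |  | 2.5 d |
| autumn | 0.0750 M | 0.0750 M | 30 mM |  | 2.5 d |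
| dusk | 0.0750 M | 0.0750 M | 60 mM |  | 2.5 d |

| run | time / h | product / % | starting material / % |
|---|---|---|---|
| south-east | 3.00 | 13.2 | 81.9 |
| south-east | 6.00 | 23.4 | 69.7 |
| south-east | 12.0 | 39.5 | 54.3 |
| south-east | 20.0 | 53.6 | 38.7 |
| south-east | 40.0 | 70.0 | 21.1 |
| north-east | 8.00 | 53.0 | 34.2 |
| north-east | 15.0 | 76.4 | 8.9 |
| north-east | 25.0 | 83.0 | 0 |
| north-east | 30.0 | 83.5 | 0 |
| north-east | 40.0 | 82.9 | 0.2 |
| south-west | 8.00 | 74.9 | 3.3 |
| south-west | 15.0 | 77.4 | 0 |
| south-west | 25.0 | 77.0 | 0.2 |
| south-west | 30.0 | 77.1 | 0.9 |
| south-west | 40.0 | 76.5 | 0.3 |

(each reading ± 0.5 percentage points)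

1. amount of product at the end, in percent of the starting material charged for midnight, spring, autumn, dusk, in this order
2. how the row runs (rises all the way / rises, then falls / falls, then rises / hardly changes / falls all the way)

- "hardly changes" means that all values lie within two and a half points (for a concentration: within two and a half percent of the largest)

The first speaker pointed to the flat ends of the larger runs. North-east stays near 83.1% and south-west near 77.0%. She read these plateaus as the selectivity at full conversion.

Between them, product drops by a fraction 0.00227 mM⁻¹ of the charge. She named this the plateau slope, the product lost per mM of initiator, as a fraction of the starting material charged. Drawn through the plateaus, the line gives spring 85.2%, autumn 81.8% and dusk 75.0%.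

The second speaker replied that the line is an estimate for a finished flask, and that a flask still holding starting material stands below it. For midnight the line gives 86.8%. He took south-east as the nearest guide. From 20.0 h to 40.0 h its starting material fell from 38.7% to 21.1%. The last 20.0 h of a run at 2.5 d repeat that interval's length. The same fraction again leaves 11.5%, and south-east's decay was slowing, so more may stay.

My reckoning for midnight is therefore 76.8%. Spring was taken as finished, a bet on north-east's 0% at 25.0 h. The crossing lies between these flasks: below it conversion holds the product down, above it the plateau slope does. The row rises from midnight to spring, then falls.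

The forecast gave 78%, 84%, 82% and 75%, with the shape rises, then falls. Its ground: “Product is stable once formed, but selectivity falls with initiator”. My reckoning stands higher at spring, 85.2% against 84%, and lower at midnight, 76.8% against 78%.

The flasks give 78.5%, 86.0%, 81.6% and 75.5%. The row runs: rises, then falls, turning at 12 mM.

    initiator → 2 initiating radical (k = 0.0475 h⁻¹)
    starting material + initiating radical → capped initiator + first chain carrier (k = 1.02 × 10⁷ M⁻¹ h⁻¹)
    reagent + first chain carrier → product + second chain carrier (k = 6.77 × 10⁵ M⁻¹ h⁻¹)
    starting material + second chain carrier → released group + first chain carrier (k = 5.65 × 10⁵ M⁻¹ h⁻¹)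
    first chain carrier → ended carrier (k = 2850 h⁻¹)
    2 first chain carrier → ended chains A (k = 8.60 × 10⁶ M⁻¹ s⁻¹)
    2 second chain carrier → ended chains B (k = 1.20 × 10⁷ M⁻¹ s⁻¹)
    starting material + released group ⇌ idle adduct, settled at all times (K = 55.9 M⁻¹)
    scavenger + released group → scavenged by-product (k = 19.7 M⁻¹ h⁻¹)

The plateau slope put spring at 85.2%, and spring stands at 86.0%. On dusk the same line gave 75.0%, and dusk stands at 75.5%. Midnight stands 8.3 percentage points under the line's 86.8%. In midnight at 2.50 d, the initiator's half-life by its own breakdown is 0.61 d, shorter than the 2.7 d of starting material by the chain step. At that time midnight holds 5.8% of its initiator charge beside 12% of its starting material.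

The numbers in the tables are simulated on assumed constants, and the scatter is random.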